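Electrophile cannot keep falling along a straight line: the slope up to the last reading would take it below zero after 8.18 h, and a flask cannot hold less than nothing.

- spring: electrophile 20 mM; nucleophile 22 mM; protic impurity 10 mM; the very flask that is asked about, followed so far
- flask: electrophile 20 mM; nucleophile 22.0 mM; protic impurity 10.0 mM; time 6.0 h

spring run (percent of the electrophile charged)

| time / min | over-reaction product / % | target / % | electrophile / % |
|---|---|---|---|
| 6.00 | 0.1 | 1.1 | 99.2 |
| 10.0 | 0 | 3.0 | 96.6 |
| 20.0 | 0.8 | 5.1 | 95.6 |
| 40.0 | 0 | 8.0 | 91.6 |
| 80.0 | 0.8 | 14.6 | 83.7 |

(scatter of a reading: 0.5 percentage points)



- the largest share of what was charged as electrophile, at 6.0 h belongs to (target / over-reaction product / electrophile)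
- the largest share itself, whichever of these holds it, in percent of the electrophile charged

So go to logarithms. Let a be the fraction of the electrophile charge left, and b the same for the nucleophile. I assume that −ln a climbs at a rate λ times b. Call λ the full-strength rate, the climb per hour with nucleophile at its charge; this is pseudo-first-order thinking. Counting b as whole up to there, the last reading gives 0.133 h⁻¹, and that carries its scatter.

Now turn the settings, one after the other. Time comes first: at full strength, 6.0 h would leave a at 44.9%. The nucleophile comes next: hours count only at strength b, so you multiply them by the mean b. The protic impurity matters through its charge, 45.5% of the nucleophile's, and I suppose it takes that whole amount by the end. The electrophile comes last: I suppose each electrophile that reacts takes one nucleophile, so each fraction that reacts costs 0.909 of that fraction in nucleophile charge.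

Try a at 60.0%. Then b ends at 18.2%, and its mean is 59.1%. That makes 3.55 h at full strength, which returns a at 62.3%. I commit to that figure, and electrophile holds the most.

The forecast says electrophile at 54%, and adds that “the range is wide”.

The flask gives electrophile as the largest share, at 64.2%.

    nucleophile + protic impurity → quenched reagent (k = 6.38 M⁻¹ h⁻¹)
    target → over-reaction product (k = 0.0477 h⁻¹)
    electrophile + nucleophile → acid set free + target (k = 7.09 M⁻¹ h⁻¹)
    nucleophile + acid set free ⇌ idle adduct, settled at all times (K = 77.3 M⁻¹)
    nucleophile + acid set free ⇌ protonated nucleophile, settled at all times (K = 19100 M⁻¹)

That stands 1.9 percentage points above my reckoning. At 6.00 h this flask keeps 20% of its nucleophile charge, less than the 64% of its electrophile charge. Run the rule backwards, dividing −ln a by 0.133 h⁻¹. Reckoned with that read rate, this flask comes to 3.33 h at full strength out of its 6.0 h. A second flask, charged alike and read at 10 h, holds 58.9% electrophile, which the same read rate turns into 3.98 h at full strength.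

Readings and results were generated by integration on assumed constants.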